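The constant of the step that makes intermediate, 4.26 × 10⁻⁵ s⁻¹, is larger than the constant of the next step, 1.60 × 10⁻⁵ s⁻¹, while a balance constant of 40 M⁻¹ ties starting material to product.

    starting material → intermediate (k1 = 4.26 × 10⁻⁵ s⁻¹)
    intermediate → product (k2 = 1.60 × 10⁻⁵ s⁻¹)
    starting material + product ⇌ idle adduct, settled at all times (K3 = 40 M⁻¹)

| setting | theta | epsilon | eta |
|---|---|---|---|
| starting material | 0.062 M | 0.062 M | 0.062 M |
| remark | a single well-mixed tank run continuously and read at steady state, 45.0 h in it on average | one stirred flow tank at steady state, fed with the mixture as stated, mean residence time 15 h | everything together in a closed stirred flask, run for 15 h |
| time |  |  | 15 h |

- the set-up with the highest amount of intermediate at the outlet or at the end, in percent of the starting material put in ("none" if the first two lie within 2 percentage points) (theta / epsilon / eta / none)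
- amount of intermediate at the outlet or at the end, in percent of the starting material put in, theta
- amount of intermediate at the outlet or at the end, in percent of the starting material put in, epsilon
- amount of intermediate at the outlet or at the end, in percent of the starting material put in, eta

- in percentages every species weighs as the starting material in it: one idle adduct counts as two
- for product the idle adduct is counted in
- the stated concentrations are those of everything mixed, before any reaction; amounts are the same in each set-up
- in an amount of product, one idle adduct counts as one product
- run time (eta): 15 h

My reckoning starts without the idle adduct, each step as first order: eta at 15 h gives 51.4 %, and the tank balances give 37.4 % for epsilon and 24.3 % for theta. Now put that first answer back in. The same sum gives eta 15.1 % product at half the run, and the balance constant times the charge is 2.5, above 1. Taking that product as unbound gives 72.8 % as the free share f, one over one plus balance constant times charge times that half-run product. Multiply the making constant by f and eta comes to 48.4 %, higher than either first-pass tank.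

The forecast names eta, with 21.4 % for theta, 33.1 % for epsilon and 48.2 % for eta, a little below mine: “The batch flask wins because the flow tanks run entirely at outlet conditions”.

The simulation gives eta, with 21.4 % for theta, 33.1 % for epsilon and 47.7 % for eta, which stands higher than epsilon by 15 percentage points against a margin of 2 points.

Watch the clock in eta: at 15.0 h intermediate is made at 0.494 of the rate at which it is used up, so it is being lost faster than it is made. Now read the same flask at 10 h. The first pass gives 7.87 % product at half that time, so f is 83.7 % and the reckoned intermediate 51.7 %. That neighbour flask holds 52.4 % intermediate, more than eta at its asked time, with 18 % of the starting material still unbound.

All constants are invented; the rest is arithmetic.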